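**Plan**
- Retrosynthesis: the C1′–O ester bond is cut first, the quinone of ring B is taken back to a 4-methoxy-1-naphthol, and ring B is then cut at C4–C3, C2–C1 and C1–C8a into an aryl(methoxy)carbene chromium complex, a terminal alkyne and one CO.
- Enabling feature: ring B (C1, C2, C3, C4, C4a, C8a) has oxygen at C1 and C4 in a para relationship, C3 is unsubstituted and C2 bears the side chain. C2–C3 is therefore the two carbons of a terminal alkyne that already holds C1′, C1 is a carbonyl ligand and C4 a carbene carbon attached to ring A.
- Forward: ring A comes from hydroquinone as its bis(methoxymethyl) ether; ring B is closed in the benzannulation (step 8); oxidation to the quinone, desilylation, esterification and acetal removal follow.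
- Stereochemistry: the only stereocentre, C1′ (S), is set by asymmetric transfer hydrogenation of a silylated ynone (step 5) and is carried through untouched.

Key step: step 8

Remark: the target is a naphthazarin whose two quinonoid tautomers interconvert freely, so the drawn tautomer is used throughout and the ring that holds the carbonyl groups in a late intermediate has no consequence once both phenols are free.

**Step 1**
Reactants: 1 hydroquinone
Product: 2 1,4-bis(methoxymethoxy)benzene
Conditions: NaH, MOMCl, DMF, 0 °C → rt
Reagents that add atoms: chloromethyl methyl ether (MOMCl), COCCl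
Why: Double Williamson O-alkylation of the bis-phenoxide with the reactive α-chloro ether gives the bis-acetal, whose oxygens later direct ortho-lithiation and which tolerates the organolithium, chromium carbonyl and oxidation steps.

**Step 2**
Reactants: 2 1,4-bis(methoxymethoxy)benzene; 3 chromium hexacarbonyl, Cr(CO)6
Product: 6 pentacarbonyl{[2,5-bis(methoxymethoxy)phenyl](methoxy)methylidene}chromium, via 2,5-bis(methoxymethoxy)phenyllithium 4 (not isolated), via lithium acylpentacarbonylchromate 5 (not isolated)
Conditions: n-BuLi, TMEDA, THF, 0 °C; Cr(CO)6, Et2O, 0 °C → rt; then Me3OBF4, CH2Cl2, 0 °C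
Reagents that add atoms: trimethyloxonium tetrafluoroborate (Me3OBF4), C[O+](C)C.F[B-](F)(F)F
Why: Directed ortho-metalation beside an acetal oxygen (all four ring hydrogens are equivalent) gives the aryllithium, which adds to a carbonyl ligand of Cr(CO)6, and the acylchromate is O-methylated by the oxonium salt (Fischer carbene synthesis).

**Step 3**
Reactants: 7 4-methylpent-3-enoic acid
Product: 8 N-methoxy-N,4-dimethylpent-3-enamide
Conditions: MeNHOMe·HCl, EDC·HCl, N-methylmorpholine, CH2Cl2, 0 °C → rt
Reagents that add atoms: N,O-dimethylhydroxylamine hydrochloride, CNOC.Cl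
Why: Carbodiimide-mediated amidation (Weinreb amide formation) runs under near-neutral conditions that should leave the β,γ-double bond out of conjugation.

**Step 4**
Reactants: 8 N-methoxy-N,4-dimethylpent-3-enamide; 9 trimethylsilylacetylene
Product: 11 6-methyl-1-(trimethylsilyl)hept-5-en-1-yn-3-one, via lithium (trimethylsilyl)acetylide 10 (not isolated)
Conditions: 9, n-BuLi, THF, −78 °C; then 8, −78 → −20 °C; inverse quench into cold 1 M HCl
Reagents that add atoms: none
Why: In this Weinreb ketone synthesis the acetylide adds once to give a chelated tetrahedral adduct that releases the ynone only on the cold acidic inverse quench, which also protonates the liberated hydroxylamine before it can add to the ynone.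

**Step 5**
Reactants: 11 6-methyl-1-(trimethylsilyl)hept-5-en-1-yn-3-one
Product: 12 (S)-6-methyl-1-(trimethylsilyl)hept-5-en-1-yn-3-ol
Conditions: Ru[(S,S)-TsNCH(Ph)CH(Ph)NH](η6-p-cymene) (1 mol %), i-PrOH, rt
Reagents that add atoms: none
Why: In this Noyori–Ikariya asymmetric transfer hydrogenation the alkynyl group plays the part of the aryl group of an aryl ketone in the six-membered Ru–H/N–H transition state, so the (S,S)-ligand should deliver hydride to the face that gives the (S)-carbinol, and the base-free amido catalyst should leave the skipped olefin in place.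

**Step 6**
Reactants: 12 (S)-6-methyl-1-(trimethylsilyl)hept-5-en-1-yn-3-ol
Product: 13 (S)-3-(tert-butyldimethylsilyloxy)-6-methyl-1-(trimethylsilyl)hept-5-en-1-yne
Conditions: TBSCl, imidazole, DMF, rt
Reagents that add atoms: tert-butyldimethylsilyl chloride (TBSCl), CC(C)(C)[Si](C)(C)Cl
Why: Imidazole-promoted O-silylation of the secondary alcohol breaks no bond at the stereocentre and gives an ether that tolerates the chromium chemistry and keeps the intermediate non-volatile.

**Step 7**
Reactants: 13 (S)-3-(tert-butyldimethylsilyloxy)-6-methyl-1-(trimethylsilyl)hept-5-en-1-yne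
Product: 14 (S)-3-(tert-butyldimethylsilyloxy)-6-methylhept-5-en-1-yne
Conditions: K2CO3 (cat.), MeOH, rt
Reagents that add atoms: none
Why: Methoxide-mediated protodesilylation cleaves only the C(sp)–Si bond, since an acetylide is a far better leaving group from silicon than the alkoxide of the hindered silyl ether.

**Step 8**
Reactants: 6 pentacarbonyl{[2,5-bis(methoxymethoxy)phenyl](methoxy)methylidene}chromium; 14 (S)-3-(tert-butyldimethylsilyloxy)-6-methylhept-5-en-1-yne
Product: 16 2-[(S)-1-(tert-butyldimethylsilyloxy)-4-methylpent-3-enyl]-4-methoxy-5,8-bis(methoxymethoxy)naphthalen-1-ol, via tricarbonylchromium naphthol complex 15 (not isolated)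
Conditions: 6 (1.3 equiv), THF (0.05 M), 50 °C, Ar; then air, Et2O, rt
Reagents that add atoms: none
Why: Loss of one CO from the zerovalent chromium centre lets the alkyne coordinate and insert into the Cr=C bond with its unsubstituted terminus joining the carbene carbon (C4–C3), and the vinylcarbene so formed takes up a CO ligand (C2–C1) to give a chromium-bound vinylketene. Ring B closes by 6π-electrocyclisation of this ketene onto the only hydrogen-bearing ortho carbon of the aryl group (C1–C8a), and enolisation gives the naphthol as its Cr(CO)3 complex 15, from which air removes the metal. The closest known reaction type is the Dötz benzannulation of aryl(alkoxy)carbene chromium complexes with terminal alkynes, for which ortho-alkoxyaryl carbenes and propargylic silyl ethers are established partners. No stereocentre is formed, and C1′ lies outside the reacting atoms, so its (S) configuration is carried through. The step needs CO insertion and electrocyclisation to outrun indene, furan and cyclobutenone formation, which a methoxy carbene in a coordinating ether solvent at moderate temperature and dilution favours, and it needs the side chain beside the new hydroxyl, which the steric bias of a terminal alkyne secures (the opposite orientation would in any case converge on the same quinone in step 9). The trisubstituted olefin is only two carbons away from the vinylcarbene carbon, so its intramolecular cyclopropanation would require a bicyclo[2.1.0]pentane and should not compete.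

**Step 9**
Reactants: 16 2-[(S)-1-(tert-butyldimethylsilyloxy)-4-methylpent-3-enyl]-4-methoxy-5,8-bis(methoxymethoxy)naphthalen-1-ol
Product: 17 2-[(S)-1-(tert-butyldimethylsilyloxy)-4-methylpent-3-enyl]-5,8-bis(methoxymethoxy)naphthalene-1,4-dione
Conditions: PhI(OAc)2, MeCN/H2O, 0 °C
Reagents that add atoms: water, O
Why: Hypervalent-iodine oxidative demethylation of a para-methoxyphenol (ligand exchange of the free naphthol at iodine, attack of water at C4, loss of methanol) gives the quinone and engages only ring B, because ring A has no free hydroxyl.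

**Step 10**
Reactants: 17 2-[(S)-1-(tert-butyldimethylsilyloxy)-4-methylpent-3-enyl]-5,8-bis(methoxymethoxy)naphthalene-1,4-dione
Product: 18 2-[(S)-1-hydroxy-4-methylpent-3-enyl]-5,8-bis(methoxymethoxy)naphthalene-1,4-dione
Conditions: HF·pyridine, pyridine, THF, 0 °C → rt
Reagents that add atoms: none
Why: Fluoride-driven desilylation under buffered, weakly acidic conditions avoids the free alkoxide that could isomerise a 2-(1-hydroxyalkyl)quinone, breaks no bond at C1′ and leaves the acetals on.

**Step 11**
Reactants: 18 2-[(S)-1-hydroxy-4-methylpent-3-enyl]-5,8-bis(methoxymethoxy)naphthalene-1,4-dione; 19 3-methylbut-2-enoic acid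
Product: 20 (S)-1-[5,8-bis(methoxymethoxy)-1,4-dioxo-1,4-dihydronaphthalen-2-yl]-4-methylpent-3-enyl 3-methylbut-2-enoate
Conditions: DCC, DMAP (cat.), CH2Cl2, 0 °C → rt
Reagents that add atoms: none
Why: Steglich esterification acylates the only free hydroxyl through the acylpyridinium formed from the O-acylisourea, with retention at C1′ because the carbinol C–O bond is not broken, and catalytic DMAP without added amine base should keep the acyl group conjugated.

**Step 12**
Reactants: 20 (S)-1-[5,8-bis(methoxymethoxy)-1,4-dioxo-1,4-dihydronaphthalen-2-yl]-4-methylpent-3-enyl 3-methylbut-2-enoate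
Product: 21 alkannin β,β-dimethylacrylate [(S)-1-(5,8-dihydroxy-1,4-dioxo-1,4-dihydronaphthalen-2-yl)-4-methylpent-3-enyl 3-methylbut-2-enoate]
Conditions: HCl (cat.), MeOH/CH2Cl2, 0 °C → rt
Reagents that add atoms: none
Why: Acid-catalysed transacetalisation to methanol removes both methoxymethyl groups, assisted by the peri carbonyl oxygens that hydrogen-bond the released phenols, under conditions that should be too mild to solvolyse the ester or add to the trisubstituted olefin.

**Compound list**
1 | hydroquinone | Oc1ccc(O)cc1 | starting material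
2 | 1,4-bis(methoxymethoxy)benzene | COCOc1ccc(OCOC)cc1 | intermediate
3 | chromium hexacarbonyl, Cr(CO)6 | O=C=[Cr](=C=O)(=C=O)(=C=O)(=C=O)=C=O | starting material
4 | 2,5-bis(methoxymethoxy)phenyllithium | [Li]c1cc(OCOC)ccc1OCOC | intermediate
5 | lithium pentacarbonyl{[2,5-bis(methoxymethoxy)phenyl](oxido)methylidene}chromate | [Li+].[O-]C(=[Cr](=C=O)(=C=O)(=C=O)(=C=O)=C=O)c1cc(OCOC)ccc1OCOC | intermediate
6 | pentacarbonyl{[2,5-bis(methoxymethoxy)phenyl](methoxy)methylidene}chromium | COC(=[Cr](=C=O)(=C=O)(=C=O)(=C=O)=C=O)c1cc(OCOC)ccc1OCOC | intermediate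
7 | 4-methylpent-3-enoic acid | CC(C)=CCC(=O)O | starting material
8 | N-methoxy-N,4-dimethylpent-3-enamide | CC(C)=CCC(=O)N(C)OC | intermediate
9 | trimethylsilylacetylene | C#C[Si](C)(C)C | starting material
10 | lithium (trimethylsilyl)acetylide | [Li]C#C[Si](C)(C)C | intermediate
11 | 6-methyl-1-(trimethylsilyl)hept-5-en-1-yn-3-one | CC(C)=CCC(=O)C#C[Si](C)(C)C | intermediate
12 | (S)-6-methyl-1-(trimethylsilyl)hept-5-en-1-yn-3-ol | CC(C)=CC[C@H](O)C#C[Si](C)(C)C | intermediate
13 | (S)-3-(tert-butyldimethylsilyloxy)-6-methyl-1-(trimethylsilyl)hept-5-en-1-yne | CC(C)=CC[C@H](O[Si](C)(C)C(C)(C)C)C#C[Si](C)(C)C | intermediate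
14 | (S)-3-(tert-butyldimethylsilyloxy)-6-methylhept-5-en-1-yne | CC(C)=CC[C@H](O[Si](C)(C)C(C)(C)C)C#C | intermediate
15 | tricarbonyl{η6-2-[(S)-1-(tert-butyldimethylsilyloxy)-4-methylpent-3-enyl]-4-methoxy-5,8-bis(methoxymethoxy)naphthalen-1-ol}chromium, Cr(CO)3 bound to ring B (arene and Cr(CO)3 written joined by a dot) | CC(C)=CC[C@H](O[Si](C)(C)C(C)(C)C)c1cc(OC)c2c(OCOC)ccc(OCOC)c2c1O.O=C=[Cr](=C=O)=C=O | intermediate
16 | 2-[(S)-1-(tert-butyldimethylsilyloxy)-4-methylpent-3-enyl]-4-methoxy-5,8-bis(methoxymethoxy)naphthalen-1-ol | CC(C)=CC[C@H](O[Si](C)(C)C(C)(C)C)c1cc(OC)c2c(OCOC)ccc(OCOC)c2c1O | intermediate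
17 | 2-[(S)-1-(tert-butyldimethylsilyloxy)-4-methylpent-3-enyl]-5,8-bis(methoxymethoxy)naphthalene-1,4-dione | CC(C)=CC[C@H](O[Si](C)(C)C(C)(C)C)C1=CC(=O)c2c(OCOC)ccc(OCOC)c2C1=O | intermediate
18 | 2-[(S)-1-hydroxy-4-methylpent-3-enyl]-5,8-bis(methoxymethoxy)naphthalene-1,4-dione | CC(C)=CC[C@H](O)C1=CC(=O)c2c(OCOC)ccc(OCOC)c2C1=O | intermediate
19 | 3-methylbut-2-enoic acid | CC(C)=CC(=O)O | starting material
20 | (S)-1-[5,8-bis(methoxymethoxy)-1,4-dioxo-1,4-dihydronaphthalen-2-yl]-4-methylpent-3-enyl 3-methylbut-2-enoate | CC(C)=CC[C@H](OC(=O)C=C(C)C)C1=CC(=O)c2c(OCOC)ccc(OCOC)c2C1=O | intermediate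
21 | alkannin β,β-dimethylacrylate, (S)-1-(5,8-dihydroxy-1,4-dioxo-1,4-dihydronaphthalen-2-yl)-4-methylpent-3-enyl 3-methylbut-2-enoate | CC(C)=CC[C@H](OC(=O)C=C(C)C)C1=CC(=O)c2c(O)ccc(O)c2C1=O | target

**Total step count:** 12
**Longest linear sequence:** 10 steps (7 → 8 → 11 → 12 → 13 → 14 → 16 → 17 → 18 → 20 → 21); the arene branch (1 → 2 → 6) joins at step 8.

**Steps most likely to fail**

Step 8. The chromium vinylcarbene or vinylketene may be diverted before ring closure (indene, furan or cyclobutenone formation, alkyne oligomerisation). Chelation of the ortho acetal oxygen to chromium and the bulk beside the alkyne would favour this. The fallback gives up the benzannulation: the side chain is joined to a preformed naphthalene by directed ortho-metalation and acylation, and C1′ is set by reagent-controlled ketone reduction. It sets out from 8 and comes back to the route at 20.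
- Purchased naphthazarin F1 is reduced with Na2S2O4 in aqueous THF to leuconaphthazarin F2. Exhaustive alkylation (NaH, MOMCl, DMF) should give 1,4,5,8-tetrakis(methoxymethoxy)naphthalene F3, whose four free ring positions are equivalent.
- Lithiation (n-BuLi, TMEDA, THF, 0 °C) and addition to 8 should give the aryl ketone F4.
- Reduction with (−)-Ipc2BCl, in which the aryl group acts as the large substituent, should give the (S)-alcohol F5.
- Steglich esterification with 19 (DCC, DMAP cat.) gives the ester F6.
- (NH4)2Ce(NO3)6 in aqueous MeCN at 0 °C should remove two acetals oxidatively. Oxidation of the substituted ring gives 20. Oxidation of the other ring gives the isomeric quinone F7, which under the conditions of step 12 gives the same 21, because the two naphthazarin tautomers are one compound.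

Step 12. While the acetals are cleaved, the acid may solvolyse or ionise the ester at C1′ or add to the trisubstituted olefin. The fallback moves the acylation to the end, so that the acid meets only the alcohol. It sets out from 18 and comes back at 21. Dilute HCl in aqueous THF should remove both acetals from 18 to give alkannin F8. Acylation with 19 (DCC, DMAP cat., CH2Cl2, 0 °C) should then take place at the side-chain hydroxyl alone, because both phenolic hydroxyls are tied up in hydrogen bonds to the quinone carbonyls and are poor nucleophiles.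

Step 5. The skipped olefin may migrate into conjugation with the ynone under the basic amido catalyst, or the catalyst may discriminate poorly between the silylalkynyl and the allylic substituent. The fallback replaces catalyst control by resolution. It sets out from 11 and comes back at 12. Luche reduction (NaBH4, CeCl3·7H2O, MeOH, −78 °C) gives the racemic alcohol F9. Esterification with (S)-O-methylmandelic acid (DCC, DMAP cat., CH2Cl2, −10 °C) gives two diastereomeric esters: the (S)-carbinol ester F10 and the (R)-carbinol ester F11. These are to be separated by chromatography and assigned by the shielding effect of the mandelate phenyl ring. Reductive cleavage of F10 (i-Bu2AlH, CH2Cl2, −78 → 0 °C) returns 12 with the C–Si bond intact.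

**Further compounds**
F1 | step 8 | naphthazarin, 5,8-dihydroxynaphthalene-1,4-dione (purchased) | O=C1C=CC(=O)c2c(O)ccc(O)c12
F2 | step 8 | leuconaphthazarin, 5,8-dihydroxy-2,3-dihydronaphthalene-1,4-dione | O=C1CCC(=O)c2c(O)ccc(O)c12
F3 | step 8 | 1,4,5,8-tetrakis(methoxymethoxy)naphthalene | COCOc1ccc(OCOC)c2c(OCOC)ccc(OCOC)c12
F4 | step 8 | 4-methyl-1-[1,4,5,8-tetrakis(methoxymethoxy)naphthalen-2-yl]pent-3-en-1-one | CC(C)=CCC(=O)c1cc(OCOC)c2c(OCOC)ccc(OCOC)c2c1OCOC
F5 | step 8 | (S)-4-methyl-1-[1,4,5,8-tetrakis(methoxymethoxy)naphthalen-2-yl]pent-3-en-1-ol | CC(C)=CC[C@H](O)c1cc(OCOC)c2c(OCOC)ccc(OCOC)c2c1OCOC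
F6 | step 8 | (S)-4-methyl-1-[1,4,5,8-tetrakis(methoxymethoxy)naphthalen-2-yl]pent-3-enyl 3-methylbut-2-enoate | CC(C)=CC[C@H](OC(=O)C=C(C)C)c1cc(OCOC)c2c(OCOC)ccc(OCOC)c2c1OCOC
F7 | step 8 | (S)-1-[1,4-bis(methoxymethoxy)-5,8-dioxo-5,8-dihydronaphthalen-2-yl]-4-methylpent-3-enyl 3-methylbut-2-enoate | CC(C)=CC[C@H](OC(=O)C=C(C)C)c1cc(OCOC)c2C(=O)C=CC(=O)c2c1OCOC
F8 | step 12 | alkannin, 5,8-dihydroxy-2-[(S)-1-hydroxy-4-methylpent-3-enyl]naphthalene-1,4-dione | CC(C)=CC[C@H](O)C1=CC(=O)c2c(O)ccc(O)c2C1=O
F9 | step 5 | rac-6-methyl-1-(trimethylsilyl)hept-5-en-1-yn-3-ol | CC(C)=CCC(O)C#C[Si](C)(C)C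
F10 | step 5 | (S)-6-methyl-1-(trimethylsilyl)hept-5-en-1-yn-3-yl (S)-2-methoxy-2-phenylacetate | CC(C)=CC[C@H](OC(=O)[C@@H](OC)c1ccccc1)C#C[Si](C)(C)C
F11 | step 5 | (R)-6-methyl-1-(trimethylsilyl)hept-5-en-1-yn-3-yl (S)-2-methoxy-2-phenylacetate | CC(C)=CC[C@@H](OC(=O)[C@@H](OC)c1ccccc1)C#C[Si](C)(C)C
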